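**Retrosynthetic overview**
1. Last disconnection: the three aryl O‑methyl and two pyrone O‑ethyl groups of a fully etherified precursor are removed together with BBr3.
2. Key disconnection, the feature the plan rests on: in each 2‑pyrone ring the C4–C5 edge (C4 with its oxygen, C5 with its methyl) is the alkyne pair of 1‑ethoxyprop‑1‑yne. Pyrone O1, C2(=O), C3 (with the benzylic CH2) and C6 (with ethyl) are O1, C6, C5 and C2 of a 2‑ethyl‑5‑(arylmethyl)‑1,3,4‑oxadiazin‑6‑one that loses N3=N4 as N2 after [4+2] addition across C2/C5.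
3. The bis(oxadiazinone) comes from the bis(arylpyruvic acid) by condensation with propanehydrazide and carbodiimide ring closure; the keto acids come from an Erlenmeyer azlactone of the 5‑acyl‑2,4,6‑trimethoxyisophthalaldehyde.
4. The dialdehyde comes from 1,3,5‑trimethoxybenzene by Friedel–Crafts acylation with isobutyryl chloride and twofold Rieche formylation.
5. Ring order: benzene ring bought; two temporary oxazolone rings; two oxadiazinone rings; both pyrone rings last, in one operation.

Key step: step 7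

Remark: 1‑ethoxyprop‑1‑yne is taken to be a catalogue reagent, and hydrazone 12 is drawn as the hydrogen‑bonded Z isomer, the one able to cyclise.

**Route**

Step 1
Reactants: 1 1,3,5‑trimethoxybenzene; 2 2‑methylpropanoyl chloride (isobutyryl chloride)
Product: 3 2‑methyl‑1‑(2,4,6‑trimethoxyphenyl)propan‑1‑one
Conditions: AlCl3 (1.2 equiv), CH2Cl2, 0 °C, 1 h; then ice‑water
Reagents that add atoms: none
Why: Friedel–Crafts acylation of the threefold‑activated symmetric arene can give only one monoketone, the twisted deactivating ketone stops a second acylation, and the short time at 0 °C should avoid AlCl3‑induced loss of an ortho methyl ether.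

Step 2
Reactants: 3 2‑methyl‑1‑(2,4,6‑trimethoxyphenyl)propan‑1‑one
Product: 5 2,4,6‑trimethoxy‑5‑(2‑methylpropanoyl)benzene‑1,3‑dicarbaldehyde, via bis(α‑chloro ether) 4 (not isolated)
Conditions: Cl2CHOMe (6 equiv), TiCl4 (6 equiv), CH2Cl2, 0 °C → rt; then ice‑water
Reagents that add atoms: dichloromethyl methyl ether, COC(Cl)Cl; water, O
Why: Rieche formylation, in which the small TiCl4‑activated chloro(methoxy)carbenium ion should substitute both remaining ring positions (each still flanked by two methoxy groups and para to the third, the di‑ortho‑substituted ketone being twisted out of conjugation), and aqueous work‑up hydrolyses the α‑chloro ethers to the aldehydes.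

Step 3
Reactants: 5 2,4,6‑trimethoxy‑5‑(2‑methylpropanoyl)benzene‑1,3‑dicarbaldehyde; 6 N‑acetylglycine (2.4 equiv)
Product: 8 (4Z,4'Z)‑bis(azlactone), each CHO of 5 converted into a (2‑methyl‑5‑oxo‑1,3‑oxazol‑4(5H)‑ylidene)methyl group, via 2‑methyl‑1,3‑oxazol‑5(4H)‑one 7 (not isolated)
Conditions: Ac2O, NaOAc (2.4 equiv), 100 °C
Reagents that add atoms: none
Why: Erlenmeyer–Plöchl azlactone synthesis, in which acetic anhydride cyclodehydrates N‑acetylglycine to the oxazolone and its acidic C4 methylene condenses with each aldehyde under acetate catalysis, the Z alkene (aryl syn to ring nitrogen) being expected although the geometry is erased in step 4.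

Step 4
Reactants: 8 (4Z,4'Z)‑bis(azlactone)
Product: 10 3,3'‑[2,4,6‑trimethoxy‑5‑(2‑methylpropanoyl)‑1,3‑phenylene]bis(2‑oxopropanoic acid), via bis(2‑acetamidoacrylic acid) 9 (not isolated)
Conditions: 3 M HCl, 1,4‑dioxane, reflux
Reagents that add atoms: water, O
Why: acid hydrolysis opens each azlactone to the 2‑acetamidoacrylic acid and then cleaves the enamide to the α‑keto acid, the standard route to arylpyruvic acids, while aryl methyl ethers and the hindered aryl ketone are inert to hot dilute HCl.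

Step 5
Reactants: 10 bis(arylpyruvic acid); 11 propanehydrazide (2.1 equiv)
Product: 12 (2Z,2'Z)‑3,3'‑[2,4,6‑trimethoxy‑5‑(2‑methylpropanoyl)‑1,3‑phenylene]bis[2‑(2‑propanoylhydrazinylidene)propanoic acid]
Conditions: EtOH, rt
Reagents that add atoms: none
Why: acylhydrazone condensation should occur only at the unhindered, strongly electrophilic α‑keto acid carbonyls (the di‑ortho‑substituted aryl isopropyl ketone is inert at room temperature), and because E and Z hydrazones interconvert both drain into the ring closure of step 6.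

Step 6
Reactants: 12 bis(N‑propanoylhydrazono acid)
Product: 13 5,5'‑{[2,4,6‑trimethoxy‑5‑(2‑methylpropanoyl)‑1,3‑phenylene]bis(methylene)}bis(2‑ethyl‑6H‑1,3,4‑oxadiazin‑6‑one)
Conditions: DCC (2.2 equiv), THF, 0 °C → rt; filter off the urea, concentrate, use at once
Reagents that add atoms: none
Why: carbodiimide cyclodehydration of α‑keto acid N‑acylhydrazones is the established entry to 1,3,4‑oxadiazin‑6‑ones (the O‑acylisourea is attacked by the hydrazide carbonyl oxygen in a 6‑exo‑trig lactonisation), and the base‑free conditions should keep the benzylic CH2 beside C5 from shifting a proton to N4.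

Step 7
Reactants: 13 bis(oxadiazinone); 14 1‑ethoxyprop‑1‑yne (6 equiv)
Product: 16 1‑{3,5‑bis[(4‑ethoxy‑6‑ethyl‑5‑methyl‑2‑oxo‑2H‑pyran‑3‑yl)methyl]‑2,4,6‑trimethoxyphenyl}‑2‑methylpropan‑1‑one, via twofold bicyclic adduct 15 (not isolated)
Conditions: toluene, 25 → 70 °C, N2
Reagents that add atoms: none
Why: Proposed new method: an alkynyl ether has not been used as the two‑carbon partner of a 1,3,4‑oxadiazin‑6‑one; the closest known reactions are the [4+2] addition/N2 extrusion of these heterocycles with alkynes and arynes to give 2‑pyrones, and the regiochemically analogous additions of ketene acetals to 3‑acyl‑2‑pyrones. The electron‑poor diazadiene C2=N3–N4=C5 of each ring should add the electron‑rich alkyne across C2 and C5 in an inverse‑demand, strongly asynchronous [4+2] step to give the 2‑oxa‑5,6‑diazabicyclo[2.2.2]octadienone 15, which loses N2 by retro‑[4+2] and leaves the aromatic 2‑pyrone. Each pyrone ring is therefore closed by an intermolecular [4+2] annulation that forms pyrone C3–C4 and C5–C6, and no stereocentre survives because the bridgehead carbons of 15 become sp2. The one selectivity needed is regiochemical: the nucleophilic methyl‑bearing alkyne carbon should bond to the ethyl‑bearing C2, the terminus of the vinylogous acyl system O=C6–C5=N4–N3=C2, because the charge building on N3 is then delocalised onto the lactone carbonyl while the ethoxy‑stabilised cationic carbon closes onto C5, which puts methyl on pyrone C5 and ethoxy on C4. Neutral conditions below 80 °C leave the hindered ketone alone, avoid retro‑ene loss of ethene from the alkynyl ether and offer no base for a proton shift from the benzylic CH2 to N4, and the electron‑rich 4‑ethoxypyrone should not react further with the electron‑rich alkyne.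

Step 8
Reactants: 16 tri‑O‑methyl bis(4‑ethoxypyrone)
Product: 17 1‑{3,5‑bis[(6‑ethyl‑4‑hydroxy‑5‑methyl‑2‑oxo‑2H‑pyran‑3‑yl)methyl]‑2,4,6‑trihydroxyphenyl}‑2‑methylpropan‑1‑one (target)
Conditions: BBr3 (12 equiv), CH2Cl2, −78 °C → rt; then MeOH, H2O
Reagents that add atoms: none
Why: BBr3 ether cleavage, in which boron binds each ether oxygen and the pyrone carbonyls (making the 4‑ethoxy groups vinylogous‑ester leaving units) and bromide removes methyl and ethyl by SN2, the borates being hydrolysed on quench while ketone, lactones and CH2 bridges should survive at or below room temperature.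

**Compound list**
1 | 1,3,5‑trimethoxybenzene | COc1cc(OC)cc(OC)c1 | starting material
2 | 2‑methylpropanoyl chloride (isobutyryl chloride) | CC(C)C(=O)Cl | starting material
3 | 2‑methyl‑1‑(2,4,6‑trimethoxyphenyl)propan‑1‑one | COc1cc(OC)c(C(=O)C(C)C)c(OC)c1 | intermediate
4 | 1‑{3,5‑bis[chloro(methoxy)methyl]‑2,4,6‑trimethoxyphenyl}‑2‑methylpropan‑1‑one (stereoisomer mixture at the two CHCl carbons; not isolated) | COC(Cl)c1c(OC)c(C(Cl)OC)c(OC)c(C(=O)C(C)C)c1OC | intermediate
5 | 2,4,6‑trimethoxy‑5‑(2‑methylpropanoyl)benzene‑1,3‑dicarbaldehyde | O=Cc1c(OC)c(C=O)c(OC)c(C(=O)C(C)C)c1OC | intermediate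
6 | N‑acetylglycine | CC(=O)NCC(=O)O | starting material
7 | 2‑methyl‑1,3‑oxazol‑5(4H)‑one (not isolated) | CC1=NCC(=O)O1 | intermediate
8 | (4Z,4'Z)‑4,4'‑{[2,4,6‑trimethoxy‑5‑(2‑methylpropanoyl)‑1,3‑phenylene]dimethanylylidene}bis(2‑methyl‑1,3‑oxazol‑5(4H)‑one) | CC1=N/C(=C\c2c(OC)c(/C=C3\N=C(C)OC3=O)c(OC)c(C(=O)C(C)C)c2OC)C(=O)O1 | intermediate
9 | (2Z,2'Z)‑3,3'‑[2,4,6‑trimethoxy‑5‑(2‑methylpropanoyl)‑1,3‑phenylene]bis(2‑acetamidoprop‑2‑enoic acid) (not isolated) | CC(=O)N/C(=C\c1c(OC)c(/C=C(\NC(C)=O)C(=O)O)c(OC)c(C(=O)C(C)C)c1OC)C(=O)O | intermediate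
10 | 3,3'‑[2,4,6‑trimethoxy‑5‑(2‑methylpropanoyl)‑1,3‑phenylene]bis(2‑oxopropanoic acid) | CC(C)C(=O)c1c(OC)c(CC(=O)C(=O)O)c(OC)c(CC(=O)C(=O)O)c1OC | intermediate
11 | propanehydrazide | CCC(=O)NN | starting material
12 | (2Z,2'Z)‑3,3'‑[2,4,6‑trimethoxy‑5‑(2‑methylpropanoyl)‑1,3‑phenylene]bis[2‑(2‑propanoylhydrazinylidene)propanoic acid] | CCC(=O)N/N=C(/Cc1c(OC)c(C/C(=N/NC(=O)CC)C(=O)O)c(OC)c(C(=O)C(C)C)c1OC)C(=O)O | intermediate
13 | 5,5'‑{[2,4,6‑trimethoxy‑5‑(2‑methylpropanoyl)‑1,3‑phenylene]bis(methylene)}bis(2‑ethyl‑6H‑1,3,4‑oxadiazin‑6‑one) | CCC1=NN=C(Cc2c(OC)c(CC3=NN=C(CC)OC3=O)c(OC)c(C(=O)C(C)C)c2OC)C(=O)O1 | intermediate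
14 | 1‑ethoxyprop‑1‑yne | CC#COCC | starting material
15 | 4,4'‑{[2,4,6‑trimethoxy‑5‑(2‑methylpropanoyl)‑1,3‑phenylene]bis(methylene)}bis(8‑ethoxy‑1‑ethyl‑7‑methyl‑2‑oxa‑5,6‑diazabicyclo[2.2.2]octa‑5,7‑dien‑3‑one) (each bicycle racemic, diastereomer mixture; not isolated) | CCC12OC(=O)C(Cc3c(OC)c(CC45N=NC(CC)(OC4=O)C(C)=C5OCC)c(OC)c(C(=O)C(C)C)c3OC)(N=N1)C(OCC)=C2C | intermediate
16 | 1‑{3,5‑bis[(4‑ethoxy‑6‑ethyl‑5‑methyl‑2‑oxo‑2H‑pyran‑3‑yl)methyl]‑2,4,6‑trimethoxyphenyl}‑2‑methylpropan‑1‑one | CCOc1c(C)c(CC)oc(=O)c1Cc1c(OC)c(Cc2c(OCC)c(C)c(CC)oc2=O)c(OC)c(C(=O)C(C)C)c1OC | intermediate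
17 | 1‑{3,5‑bis[(6‑ethyl‑4‑hydroxy‑5‑methyl‑2‑oxo‑2H‑pyran‑3‑yl)methyl]‑2,4,6‑trihydroxyphenyl}‑2‑methylpropan‑1‑one | CCc1oc(=O)c(Cc2c(O)c(Cc3c(O)c(C)c(CC)oc3=O)c(O)c(C(=O)C(C)C)c2O)c(O)c1C | target

**Step count**
Total steps: 8. Longest linear sequence: 8 steps (1 → 17).

**Steps most likely to fail**

Step 7 (new use of an alkynyl ether). The cycloaddition may take the opposite orientation, and the bicycle may expel CO2 in place of N2. The diazadiene may also be lost by proton shift from the benzylic CH2 to N4 before it is trapped, or the alkynyl ether may decompose by retro‑ene loss of ethene. Fallback by known chemistry: the pyrone rings are made first and then attached to the core. Methyl 3‑oxopentanoate is converted into its dianion (NaH, then n‑BuLi, THF, 0 °C) and acylated at C4 with N‑methoxy‑N‑methylpropanamide to give methyl 4‑methyl‑3,5‑dioxoheptanoate F1 (racemic at C4, largely enolised). DBU in refluxing toluene lactonises it to 6‑ethyl‑4‑hydroxy‑5‑methyl‑2H‑pyran‑2‑one F2. Setting out from dialdehyde 5, twofold reductive alkylation of F2 (L‑proline cat., Hantzsch ester, CH2Cl2, rt; Knoevenagel condensation at pyrone C3 and in situ transfer hydrogenation of the new alkene) should give 1‑{3,5‑bis[(6‑ethyl‑4‑hydroxy‑5‑methyl‑2‑oxo‑2H‑pyran‑3‑yl)methyl]‑2,4,6‑trimethoxyphenyl}‑2‑methylpropan‑1‑one F3. BBr3 (CH2Cl2, −78 °C → rt) then removes the three aryl methyl groups, and the route is rejoined at target 17.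

Step 8 (fivefold dealkylation). Cleavage may stop short at the slower ethyl ethers, or prolonged Lewis‑acid exposure may break the electron‑rich aryl–CH2–pyrone bridges by retro‑Friedel–Crafts scrambling. Fallback: no ether is left to cleave at the end. Setting out from ketone 3, BBr3 (CH2Cl2, 0 °C → rt) gives 2‑methyl‑1‑(2,4,6‑trihydroxyphenyl)propan‑1‑one F4 at a stage with no bridge at risk. Pyrone F2 (made as in the fallback to step 7) is aminomethylated with dimethylmethylideneammonium iodide (MeCN, rt) to 3‑[(dimethylamino)methyl]‑6‑ethyl‑4‑hydroxy‑5‑methyl‑2H‑pyran‑2‑one F5. On warming with F4 (two equivalents of F5, MeCN, 60 °C) the Mannich base loses dimethylamine, and the two free ring carbons of F4 add to the resulting Michael acceptor. This is the usual methylene‑bridging reaction of acylphloroglucinols, and it returns to the route at target 17.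

Step 2 (twofold formylation). The second formylation may stall at the mono‑aldehyde, because the first formyl group and the crowded, twisted methoxy groups lower the ring's nucleophilicity, or TiCl4 may strip a methyl ether next to a carbonyl. Fallback: the two carbons are introduced at the alcohol oxidation level and then oxidised. Setting out from ketone 3, twofold bromomethylation (paraformaldehyde, 33% HBr in AcOH, 50 °C) should give 1‑[3,5‑bis(bromomethyl)‑2,4,6‑trimethoxyphenyl]‑2‑methylpropan‑1‑one F6. Its benzylic bromides are oxidised with N‑methylmorpholine N‑oxide (MeCN, rt; Kornblum‑type oxidation), rejoining the route at dialdehyde 5.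

**Further compounds**
F1 | step 7 | methyl 4‑methyl‑3,5‑dioxoheptanoate (racemic) | CCC(=O)C(C)C(=O)CC(=O)OC
F2 | step 7 | 6‑ethyl‑4‑hydroxy‑5‑methyl‑2H‑pyran‑2‑one | CCc1oc(=O)cc(O)c1C
F3 | step 7 | 1‑{3,5‑bis[(6‑ethyl‑4‑hydroxy‑5‑methyl‑2‑oxo‑2H‑pyran‑3‑yl)methyl]‑2,4,6‑trimethoxyphenyl}‑2‑methylpropan‑1‑one | CCc1oc(=O)c(Cc2c(OC)c(Cc3c(O)c(C)c(CC)oc3=O)c(OC)c(C(=O)C(C)C)c2OC)c(O)c1C
F4 | step 8 | 2‑methyl‑1‑(2,4,6‑trihydroxyphenyl)propan‑1‑one | CC(C)C(=O)c1c(O)cc(O)cc1O
F5 | step 8 | 3‑[(dimethylamino)methyl]‑6‑ethyl‑4‑hydroxy‑5‑methyl‑2H‑pyran‑2‑one | CCc1oc(=O)c(CN(C)C)c(O)c1C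
F6 | step 2 | 1‑[3,5‑bis(bromomethyl)‑2,4,6‑trimethoxyphenyl]‑2‑methylpropan‑1‑one | COc1c(CBr)c(OC)c(C(=O)C(C)C)c(OC)c1CBr
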